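## Retrosynthetic overview

1. The target comes from a bicyclic C-2 silyl ether / TMSE ester by fluoride deprotection and oxidation; its C-7 methyl comes from an enol triflate by Negishi coupling.
2. Key disconnection: both rings arise from one acyclic (E)-dienone/(E)-enoate by an intramolecular double Michael addition of its α'-lithium dienolate, and the enolate left at C-7 is trapped as the triflate.
3. Ring order: the cyclopentane ring closes first (5-exo Michael, C-7a–C-3a), then the cyclohexene ring (6-endo Michael, C-4–C-5, the bond between the two quaternary carbons), in the same flask.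
4. The acyclic precursor comes from Nozaki–Hiyama–Kishi coupling and oxidation of a phenyl-trienyl iodide (from propargyl alcohol by carboalumination and two HWE olefinations) with an aldehyde–enoate.
5. The aldehyde–enoate comes from an Evans allylation and an Evans syn-aldol (stereotriad), an HWE with a separately made TMSE phosphonate, and oxidative cleavage of a terminal alkene.

Assumption: core atoms are numbered as in the hexahydro-1H-indene name of the target (C-1 CHMe, C-2 C=O, C-3 CHEt, C-3a, C-4 C(Et)CO2H, C-5 C(Me)(dienyl), C-6 =CH, C-7 =CMe, C-7a); the C-2 silyloxy centre is temporary; TBS = tert-butyldimethylsilyl, TMSE = 2-(trimethylsilyl)ethyl, Tf = trifluoromethanesulfonyl.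

## Route

**Trienyl iodide 8 (steps 1–6)**

Step 1
Reactants: 1 prop-2-yn-1-ol
Product: 3 (E)-3-iodo-2-methylprop-2-en-1-ol, via alkenylalane 2 (not isolated)
Conditions: AlMe3 (3 equiv), Cp2ZrCl2 (0.25 equiv), CH2Cl2, 0 °C to rt; then I2, THF, −30 to 0 °C
Reagents that add atoms: AlMe3 (trimethylaluminium) C[Al](C)C; I2 (iodine) II
Why: Zirconium-catalysed Negishi carboalumination adds Me–Al syn across the alkyne with methyl on the internal carbon, and iodinolysis with retention gives only the (E)-iodide.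

Step 2
Reactants: 3 (E)-3-iodo-2-methylprop-2-en-1-ol
Product: 4 (E)-3-iodo-2-methylprop-2-enal
Conditions: activated MnO2 (15 equiv), CH2Cl2, rt
Reagents that add atoms: none
Why: Allylic oxidation with MnO2 is neutral and leaves the C–I bond and the alkene geometry untouched.

Step 3
Reactants: 4 (E)-3-iodo-2-methylprop-2-enal
Product: 5 ethyl (2E,4E)-2-ethyl-5-iodo-4-methylpenta-2,4-dienoate
Conditions: triethyl 2-phosphonobutanoate, NaH, THF, 0 °C to rt
Reagents that add atoms: triethyl 2-phosphonobutanoate CCOC(=O)C(CC)P(=O)(OCC)OCC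
Why: Horner–Wadsworth–Emmons olefination of an α-branched enal with an α-ethyl phosphonate is E-selective, placing the ester trans to the iodopropenyl group.

Step 4
Reactants: 5 ethyl (2E,4E)-2-ethyl-5-iodo-4-methylpenta-2,4-dienoate
Product: 6 (2E,4E)-2-ethyl-5-iodo-4-methylpenta-2,4-dien-1-ol
Conditions: i-Bu2AlH (2.2 equiv), CH2Cl2, −78 °C; aq. potassium sodium tartrate
Reagents that add atoms: none
Why: 1,2-Hydride reduction of the conjugated ester gives the allylic alcohol at low temperature without touching the vinyl iodide or the diene.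

Step 5
Reactants: 6 (2E,4E)-2-ethyl-5-iodo-4-methylpenta-2,4-dien-1-ol
Product: 7 (2E,4E)-2-ethyl-5-iodo-4-methylpenta-2,4-dienal
Conditions: activated MnO2 (15 equiv), CH2Cl2, rt
Reagents that add atoms: none
Why: Allylic oxidation with MnO2 gives the dienal without E/Z isomerisation.

Step 6
Reactants: 7 (2E,4E)-2-ethyl-5-iodo-4-methylpenta-2,4-dienal
Product: 8 [(1E,3E,5E)-3-ethyl-6-iodo-5-methylhexa-1,3,5-trien-1-yl]benzene
Conditions: diethyl benzylphosphonate, NaH, THF, 0 °C to rt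
Reagents that add atoms: diethyl benzylphosphonate CCOP(=O)(Cc1ccccc1)OCC
Why: Horner–Wadsworth–Emmons olefination with a benzylphosphonate anion forms the styryl double bond E-selectively.

**TMSE phosphonate 12 (steps 7–8)**

Step 7
Reactants: 9 2-(trimethylsilyl)ethanol; 10 2-bromobutanoyl bromide (racemic)
Product: 11 2-(trimethylsilyl)ethyl 2-bromobutanoate (racemic)
Conditions: pyridine, CH2Cl2, 0 °C to rt
Reagents that add atoms: none
Why: Acylation of the alcohol by the acid bromide (esterification) is much faster than displacement of the secondary α-bromide.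

Step 8
Reactants: 11 2-(trimethylsilyl)ethyl 2-bromobutanoate
Product: 12 2-(trimethylsilyl)ethyl 2-(diethoxyphosphoryl)butanoate (racemic)
Conditions: P(OEt)3 (neat), 150 °C, EtBr distilled off
Reagents that add atoms: triethyl phosphite CCOP(OCC)OCC
Why: Michaelis–Arbuzov reaction of the α-bromo ester, the same way the ethyl ester analogue is made.

**Butanoyl imide 14 (step 9)**

Step 9
Reactants: 13 (R)-4-benzyloxazolidin-2-one
Product: 14 (R)-4-benzyl-3-butanoyloxazolidin-2-one
Conditions: butanoic anhydride, Et3N, DMAP (cat.), THF, rt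
Reagents that add atoms: butanoic anhydride CCCC(=O)OC(=O)CCC
Why: DMAP-catalysed N-acylation of the oxazolidinone; the auxiliary stereocentre is not involved.

**Aldehyde–enoate 27 (steps 10–18)**

Step 10
Reactants: 15 (R)-4-benzyl-3-propanoyloxazolidin-2-one
Product: 17 (R)-4-benzyl-3-[(S)-2-methylpent-4-enoyl]oxazolidin-2-one, via sodium Z-enolate 16 (not isolated)
Conditions: NaN(SiMe3)2, THF, −78 °C; allyl iodide, −78 to −45 °C
Reagents that add atoms: allyl iodide C=CCI
Why: Evans asymmetric alkylation: the chelated Z-enolate is allylated on the face opposite the benzyl group, setting the (S) centre that becomes C-1.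

Step 11
Reactants: 17 (R)-4-benzyl-3-[(S)-2-methylpent-4-enoyl]oxazolidin-2-one
Product: 18 (S)-2-methylpent-4-en-1-ol
Conditions: LiBH4, H2O (1 equiv), Et2O, 0 °C
Reagents that add atoms: none
Why: Reductive cleavage of the exocyclic imide carbonyl by borohydride releases the alcohol and the recoverable auxiliary without touching the stereocentre.

Step 12
Reactants: 18 (S)-2-methylpent-4-en-1-ol
Product: 19 (S)-2-methylpent-4-enal
Conditions: Dess–Martin periodinane, CH2Cl2, 0 °C to rt; used at once as a cold solution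
Reagents that add atoms: none
Why: Dess–Martin oxidation is non-basic, so the α-stereocentre of the volatile aldehyde is not epimerised.

Step 13
Reactants: 14 (R)-4-benzyl-3-butanoyloxazolidin-2-one; 19 (S)-2-methylpent-4-enal
Product: 21 (R)-4-benzyl-3-[(2R,3S,4S)-2-ethyl-3-hydroxy-4-methylhept-6-enoyl]oxazolidin-2-one, via dibutylboron Z-enolate 20 (not isolated)
Conditions: Bu2BOTf, Et3N, CH2Cl2, −78 to 0 °C; then 19, −78 to 0 °C; then pH 7 buffer, MeOH, H2O2, 0 °C
Reagents that add atoms: none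
Why: Evans syn-aldol through a Zimmerman–Traxler chair of the Z-boron enolate; the auxiliary sets the (2R,3S) pair (future C-3 and the temporary C-2 carbinol), and the anti-Felkin sense towards the (S)-aldehyde is the matched case.

Step 14
Reactants: 21 (R)-4-benzyl-3-[(2R,3S,4S)-2-ethyl-3-hydroxy-4-methylhept-6-enoyl]oxazolidin-2-one
Product: 22 (R)-4-benzyl-3-[(2R,3S,4S)-3-(tert-butyldimethylsilyloxy)-2-ethyl-4-methylhept-6-enoyl]oxazolidin-2-one
Conditions: TBSOTf, 2,6-lutidine, CH2Cl2, −78 to 0 °C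
Reagents that add atoms: tert-butyldimethylsilyl triflate CC(C)(C)[Si](C)(C)OS(=O)(=O)C(F)(F)F
Why: O-Silylation with the silyl triflate protects the hindered secondary alcohol and blocks retro-aldol in later basic steps.

Step 15
Reactants: 22 (R)-4-benzyl-3-[(2R,3S,4S)-3-(tert-butyldimethylsilyloxy)-2-ethyl-4-methylhept-6-enoyl]oxazolidin-2-one
Product: 23 (2S,3S,4S)-3-(tert-butyldimethylsilyloxy)-2-ethyl-4-methylhept-6-en-1-ol
Conditions: LiBH4, MeOH (1 equiv), THF, 0 °C to rt
Reagents that add atoms: none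
Why: Borohydride reduction of the imide removes the auxiliary and gives the primary alcohol with all three stereocentres intact.

Step 16
Reactants: 23 (2S,3S,4S)-3-(tert-butyldimethylsilyloxy)-2-ethyl-4-methylhept-6-en-1-ol
Product: 24 (2R,3S,4S)-3-(tert-butyldimethylsilyloxy)-2-ethyl-4-methylhept-6-enal
Conditions: Dess–Martin periodinane, CH2Cl2, 0 °C to rt
Reagents that add atoms: none
Why: Dess–Martin oxidation gives the α-branched aldehyde under non-epimerising conditions.

Step 17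
Reactants: 24 (2R,3S,4S)-3-(tert-butyldimethylsilyloxy)-2-ethyl-4-methylhept-6-enal; 12 2-(trimethylsilyl)ethyl 2-(diethoxyphosphoryl)butanoate
Product: 25 2-(trimethylsilyl)ethyl (2E,4S,5S,6S)-5-(tert-butyldimethylsilyloxy)-2,4-diethyl-6-methylnona-2,8-dienoate
Conditions: LiCl, DBU, MeCN, rt
Reagents that add atoms: none
Why: Masamune–Roush Horner–Wadsworth–Emmons olefination is mild enough to keep the α-ethyl centre and gives the (E)-enoate, whose geometry later places the C-4 ethyl cis to C-3.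

Step 18
Reactants: 25 2-(trimethylsilyl)ethyl (2E,4S,5S,6S)-5-(tert-butyldimethylsilyloxy)-2,4-diethyl-6-methylnona-2,8-dienoate
Product: 27 2-(trimethylsilyl)ethyl (2E,4S,5S,6S)-5-(tert-butyldimethylsilyloxy)-2,4-diethyl-6-methyl-8-oxooct-2-enoate, via vicinal diol 26 (not isolated)
Conditions: OsO4 (2 mol%), NaIO4 (4 equiv), 2,6-lutidine, dioxane–H2O 3:1, rt
Reagents that add atoms: OsO4 (osmium tetroxide) O=[Os](=O)(=O)=O, its oxygen restored from NaIO4 (sodium periodate) [Na+].[O-]I(=O)(=O)=O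
Why: Lemieux–Johnson cleavage: OsO4 dihydroxylates the electron-rich monosubstituted alkene far faster than the electron-poor trisubstituted enoate, and periodate cleaves the diol.

**Coupling and endgame (steps 19–24)**

Step 19
Reactants: 27 2-(trimethylsilyl)ethyl (2E,4S,5S,6S)-5-(tert-butyldimethylsilyloxy)-2,4-diethyl-6-methyl-8-oxooct-2-enoate; 8 [(1E,3E,5E)-3-ethyl-6-iodo-5-methylhexa-1,3,5-trien-1-yl]benzene
Product: 29 2-(trimethylsilyl)ethyl (2E,4S,5S,6S,9E,11E,13E)-5-(tert-butyldimethylsilyloxy)-2,4,12-triethyl-8-hydroxy-6,10-dimethyl-14-phenyltetradeca-2,9,11,13-tetraenoate (both C-8 epimers), via alkenylchromium dichloride 28 (not isolated)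
Conditions: CrCl2 (6 equiv), NiCl2 (2 mol%), DMSO, rt
Reagents that add atoms: none
Why: Nozaki–Hiyama–Kishi coupling: the alkenylchromium species adds only to the aldehyde, with retention of alkene geometry and no attack on the enoate; the new carbinol centre is removed in the next step.

Step 20
Reactants: 29 the C-8 carbinol (both epimers)
Product: 30 2-(trimethylsilyl)ethyl (2E,4S,5S,6S,9E,11E,13E)-5-(tert-butyldimethylsilyloxy)-2,4,12-triethyl-6,10-dimethyl-8-oxo-14-phenyltetradeca-2,9,11,13-tetraenoate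
Conditions: activated MnO2 (20 equiv), CH2Cl2, rt
Reagents that add atoms: none
Why: Allylic oxidation of the trienyl carbinol with MnO2 gives the (E)-dienone under neutral conditions and merges both epimers.

Step 21
Reactants: 30 the acyclic dienone–enoate
Product: 34 2-(trimethylsilyl)ethyl (1S,2S,3S,3aS,4R,5S,7aR)-2-(tert-butyldimethylsilyloxy)-3,4-diethyl-5-[(1E,3E)-2-ethyl-4-phenylbuta-1,3-dien-1-yl]-1,5-dimethyl-7-(trifluoromethanesulfonyloxy)-2,3,3a,4,5,7a-hexahydro-1H-indene-4-carboxylate, via lithium dienolate 31 (not isolated), via monocyclic ester enolate 32 (not isolated), via bicyclic lithium enolate 33 (not isolated)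
Conditions: LiN(SiMe3)2 (1.2 equiv), THF, −78 °C to 0 °C; then Comins' reagent, −78 °C to 0 °C
Reagents that add atoms: Comins' reagent, N-(5-chloropyridin-2-yl)bis(trifluoromethanesulfonimide) FC(F)(F)S(=O)(=O)N(c1ccc(Cl)cn1)S(=O)(=O)C(F)(F)F
Why: Kinetic α'-deprotonation gives the cross-conjugated dienolate, which undergoes an intramolecular double Michael addition (5-exo-trig onto the enoate, then 6-endo-trig of the ester enolate onto the dienone β-carbon) through a lithium-chelated, ester-endo array with the tether methyl and ethyl groups pseudo-equatorial; this sets the trans ring fusion (C-3a, C-7a) and both quaternary centres (C-4 ethyl cis to C-3 from the E-enoate, C-5 methyl cis to it from the E-enone), and O-triflation fixes the regiodefined C-6/C-7 enolate.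

Step 22
Reactants: 34 the bicyclic enol triflate
Product: 35 2-(trimethylsilyl)ethyl (1S,2S,3S,3aR,4R,5R,7aR)-2-(tert-butyldimethylsilyloxy)-3,4-diethyl-5-[(1E,3E)-2-ethyl-4-phenylbuta-1,3-dien-1-yl]-1,5,7-trimethyl-2,3,3a,4,5,7a-hexahydro-1H-indene-4-carboxylate
Conditions: Me2Zn (2 equiv), Pd(PPh3)4 (5 mol%, zerovalent palladium), THF, 0 °C to rt
Reagents that add atoms: Me2Zn (dimethylzinc) C[Zn]C
Why: Negishi cross-coupling replaces the triflate by methyl with the double bond fixed at C-6/C-7; the hindered ester, silyl ether and diene are inert to it.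

Step 23
Reactants: 35 the bicyclic silyl ether TMSE ester
Product: 36 (1S,2S,3S,3aR,4R,5R,7aR)-3,4-diethyl-5-[(1E,3E)-2-ethyl-4-phenylbuta-1,3-dien-1-yl]-2-hydroxy-1,5,7-trimethyl-2,3,3a,4,5,7a-hexahydro-1H-indene-4-carboxylic acid
Conditions: Bu4NF (5 equiv), THF, rt to 50 °C; aq. citric acid work-up
Reagents that add atoms: none
Why: Fluoride cleaves the Si–O bond of the TBS ether and fragments the TMSE ester at silicon, which frees the neopentyl-type acid without any attack at the hindered carbonyl.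

Step 24
Reactants: 36 the hydroxy acid
Product: 37 (1S,3S,3aR,4R,5R,7aR)-3,4-diethyl-5-[(1E,3E)-2-ethyl-4-phenylbuta-1,3-dien-1-yl]-1,5,7-trimethyl-2-oxo-2,3,3a,4,5,7a-hexahydro-1H-indene-4-carboxylic acid (target)
Conditions: Dess–Martin periodinane, CH2Cl2, rt
Reagents that add atoms: none
Why: Dess–Martin oxidation of the secondary alcohol gives the C-2 ketone; C-1 and C-3 are already in the thermodynamically preferred arrangement (each trans to its ring-fusion neighbour), so there is no drive to epimerise.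

## Compound list

1 | prop-2-yn-1-ol | C#CCO | starting material
2 | (E)-[3-(dimethylalumanyloxy)-2-methylprop-1-en-1-yl]dimethylalumane | C[Al](C)/C=C(\C)CO[Al](C)C | intermediate
3 | (E)-3-iodo-2-methylprop-2-en-1-ol | I/C=C(\C)CO | intermediate
4 | (E)-3-iodo-2-methylprop-2-enal | I/C=C(\C)C=O | intermediate
5 | ethyl (2E,4E)-2-ethyl-5-iodo-4-methylpenta-2,4-dienoate | I/C=C(C)/C=C(\CC)C(=O)OCC | intermediate
6 | (2E,4E)-2-ethyl-5-iodo-4-methylpenta-2,4-dien-1-ol | I/C=C(C)/C=C(\CC)CO | intermediate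
7 | (2E,4E)-2-ethyl-5-iodo-4-methylpenta-2,4-dienal | I/C=C(C)/C=C(\CC)C=O | intermediate
8 | [(1E,3E,5E)-3-ethyl-6-iodo-5-methylhexa-1,3,5-trien-1-yl]benzene | I/C=C(C)/C=C(CC)/C=C/c1ccccc1 | intermediate
9 | 2-(trimethylsilyl)ethanol | C[Si](C)(C)CCO | starting material
10 | 2-bromobutanoyl bromide (racemic) | CCC(Br)C(Br)=O | starting material
11 | 2-(trimethylsilyl)ethyl 2-bromobutanoate (racemic) | CCC(Br)C(=O)OCC[Si](C)(C)C | intermediate
12 | 2-(trimethylsilyl)ethyl 2-(diethoxyphosphoryl)butanoate (racemic) | CCC(C(=O)OCC[Si](C)(C)C)P(=O)(OCC)OCC | intermediate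
13 | (R)-4-benzyloxazolidin-2-one | O=C1N[C@H](Cc2ccccc2)CO1 | starting material
14 | (R)-4-benzyl-3-butanoyloxazolidin-2-one | CCCC(=O)N1[C@H](Cc2ccccc2)COC1=O | intermediate
15 | (R)-4-benzyl-3-propanoyloxazolidin-2-one | CCC(=O)N1[C@H](Cc2ccccc2)COC1=O | starting material
16 | sodium (Z)-enolate of 15 | [Na+].C/C=C(\[O-])N1[C@H](Cc2ccccc2)COC1=O | intermediate
17 | (R)-4-benzyl-3-[(S)-2-methylpent-4-enoyl]oxazolidin-2-one | C=CC[C@H](C)C(=O)N1[C@H](Cc2ccccc2)COC1=O | intermediate
18 | (S)-2-methylpent-4-en-1-ol | C=CC[C@H](C)CO | intermediate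
19 | (S)-2-methylpent-4-enal | C=CC[C@H](C)C=O | intermediate
20 | dibutylboron (Z)-enolate of 14 | CC/C=C(\OB(CCCC)CCCC)N1[C@H](Cc2ccccc2)COC1=O | intermediate
21 | (R)-4-benzyl-3-[(2R,3S,4S)-2-ethyl-3-hydroxy-4-methylhept-6-enoyl]oxazolidin-2-one | C=CC[C@H](C)[C@H](O)[C@@H](CC)C(=O)N1[C@H](Cc2ccccc2)COC1=O | intermediate
22 | (R)-4-benzyl-3-[(2R,3S,4S)-3-(tert-butyldimethylsilyloxy)-2-ethyl-4-methylhept-6-enoyl]oxazolidin-2-one | C=CC[C@H](C)[C@H](O[Si](C)(C)C(C)(C)C)[C@@H](CC)C(=O)N1[C@H](Cc2ccccc2)COC1=O | intermediate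
23 | (2S,3S,4S)-3-(tert-butyldimethylsilyloxy)-2-ethyl-4-methylhept-6-en-1-ol | C=CC[C@H](C)[C@H](O[Si](C)(C)C(C)(C)C)[C@@H](CC)CO | intermediate
24 | (2R,3S,4S)-3-(tert-butyldimethylsilyloxy)-2-ethyl-4-methylhept-6-enal | C=CC[C@H](C)[C@H](O[Si](C)(C)C(C)(C)C)[C@@H](CC)C=O | intermediate
25 | 2-(trimethylsilyl)ethyl (2E,4S,5S,6S)-5-(tert-butyldimethylsilyloxy)-2,4-diethyl-6-methylnona-2,8-dienoate | C=CC[C@H](C)[C@H](O[Si](C)(C)C(C)(C)C)[C@@H](CC)/C=C(\CC)C(=O)OCC[Si](C)(C)C | intermediate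
26 | 2-(trimethylsilyl)ethyl (2E,4S,5S,6S)-5-(tert-butyldimethylsilyloxy)-2,4-diethyl-8,9-dihydroxy-6-methylnon-2-enoate (both C-8 epimers) | OCC(O)C[C@H](C)[C@H](O[Si](C)(C)C(C)(C)C)[C@@H](CC)/C=C(\CC)C(=O)OCC[Si](C)(C)C | intermediate
27 | 2-(trimethylsilyl)ethyl (2E,4S,5S,6S)-5-(tert-butyldimethylsilyloxy)-2,4-diethyl-6-methyl-8-oxooct-2-enoate | O=CC[C@H](C)[C@H](O[Si](C)(C)C(C)(C)C)[C@@H](CC)/C=C(\CC)C(=O)OCC[Si](C)(C)C | intermediate
28 | [(1E,3E,5E)-4-ethyl-2-methyl-6-phenylhexa-1,3,5-trien-1-yl]chromium dichloride (trivalent chromium) | Cl[Cr](Cl)/C=C(C)/C=C(CC)/C=C/c1ccccc1 | intermediate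
29 | 2-(trimethylsilyl)ethyl (2E,4S,5S,6S,9E,11E,13E)-5-(tert-butyldimethylsilyloxy)-2,4,12-triethyl-8-hydroxy-6,10-dimethyl-14-phenyltetradeca-2,9,11,13-tetraenoate (both C-8 epimers) | OC(/C=C(C)/C=C(CC)/C=C/c1ccccc1)C[C@H](C)[C@H](O[Si](C)(C)C(C)(C)C)[C@@H](CC)/C=C(\CC)C(=O)OCC[Si](C)(C)C | intermediate
30 | 2-(trimethylsilyl)ethyl (2E,4S,5S,6S,9E,11E,13E)-5-(tert-butyldimethylsilyloxy)-2,4,12-triethyl-6,10-dimethyl-8-oxo-14-phenyltetradeca-2,9,11,13-tetraenoate | O=C(/C=C(C)/C=C(CC)/C=C/c1ccccc1)C[C@H](C)[C@H](O[Si](C)(C)C(C)(C)C)[C@@H](CC)/C=C(\CC)C(=O)OCC[Si](C)(C)C | intermediate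
31 | lithium cross-conjugated dienolate of 30 (deprotonated at the CH2 next to the ketone) | [Li+].[O-]C(/C=C(C)/C=C(CC)/C=C/c1ccccc1)=C[C@H](C)[C@H](O[Si](C)(C)C(C)(C)C)[C@@H](CC)/C=C(\CC)C(=O)OCC[Si](C)(C)C | intermediate
32 | lithium ester enolate of the monocyclic Michael adduct (cyclopentane closed, acyl and enolate-bearing carbons trans) | [Li+].CCC(/C=C/c1ccccc1)=C\C(C)=C\C(=O)[C@@H]1[C@H]([C@H](CC)[C@@H](O[Si](C)(C)C(C)(C)C)[C@H]1C)C(CC)=C([O-])OCC[Si](C)(C)C | intermediate
33 | lithium C-6/C-7 enolate of the bicyclic C-7 ketone (configuration as in 34) | [Li+].CCC(/C=C/c1ccccc1)=C\[C@@]1(C)C=C([O-])[C@@H]2[C@H]([C@H](CC)[C@@H](O[Si](C)(C)C(C)(C)C)[C@H]2C)[C@@]1(CC)C(=O)OCC[Si](C)(C)C | intermediate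
34 | 2-(trimethylsilyl)ethyl (1S,2S,3S,3aS,4R,5S,7aR)-2-(tert-butyldimethylsilyloxy)-3,4-diethyl-5-[(1E,3E)-2-ethyl-4-phenylbuta-1,3-dien-1-yl]-1,5-dimethyl-7-(trifluoromethanesulfonyloxy)-2,3,3a,4,5,7a-hexahydro-1H-indene-4-carboxylate | CCC(/C=C/c1ccccc1)=C\[C@@]1(C)C=C(OS(=O)(=O)C(F)(F)F)[C@@H]2[C@H]([C@H](CC)[C@@H](O[Si](C)(C)C(C)(C)C)[C@H]2C)[C@@]1(CC)C(=O)OCC[Si](C)(C)C | intermediate
35 | 2-(trimethylsilyl)ethyl (1S,2S,3S,3aR,4R,5R,7aR)-2-(tert-butyldimethylsilyloxy)-3,4-diethyl-5-[(1E,3E)-2-ethyl-4-phenylbuta-1,3-dien-1-yl]-1,5,7-trimethyl-2,3,3a,4,5,7a-hexahydro-1H-indene-4-carboxylate | CCC(/C=C/c1ccccc1)=C\[C@@]1(C)C=C(C)[C@@H]2[C@H]([C@H](CC)[C@@H](O[Si](C)(C)C(C)(C)C)[C@H]2C)[C@@]1(CC)C(=O)OCC[Si](C)(C)C | intermediate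
36 | (1S,2S,3S,3aR,4R,5R,7aR)-3,4-diethyl-5-[(1E,3E)-2-ethyl-4-phenylbuta-1,3-dien-1-yl]-2-hydroxy-1,5,7-trimethyl-2,3,3a,4,5,7a-hexahydro-1H-indene-4-carboxylic acid | CCC(/C=C/c1ccccc1)=C\[C@@]1(C)C=C(C)[C@@H]2[C@H]([C@H](CC)[C@@H](O)[C@H]2C)[C@@]1(CC)C(=O)O | intermediate
37 | (1S,3S,3aR,4R,5R,7aR)-3,4-diethyl-5-[(1E,3E)-2-ethyl-4-phenylbuta-1,3-dien-1-yl]-1,5,7-trimethyl-2-oxo-2,3,3a,4,5,7a-hexahydro-1H-indene-4-carboxylic acid | CCC(/C=C/c1ccccc1)=C\[C@@]1(C)C=C(C)[C@@H]2[C@H]([C@H](CC)C(=O)[C@H]2C)[C@@]1(CC)C(=O)O | target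

## Step count and risks

Total step count: 24.
Longest linear sequence: 15 steps (steps 10–24, from 15 to 37); the side branches are steps 1–6 (iodide 8), steps 7–8 (phosphonate 12) and step 9 (imide 14).

Steps most likely to fail:

Step 21 (double Michael addition and triflation). The second, 6-endo addition joins two quaternary carbons and the configuration at C-5 rests on a compact chelated transition state; the reaction may stop at the monocyclic stage or give a C-5 epimer. The fallback sets out from 30. Deprotonation with LiN(SiMe3)2 in the presence of Me3SiCl at −78 °C traps the kinetic enolate as the cross-conjugated 2-(trimethylsilyloxy)diene F1. Heating F1 in toluene at 110–140 °C then closes both rings in a thermal intramolecular Diels–Alder reaction, whose suprafacial course ties the C-5 configuration to the E geometry of the diene, and gives the bicyclic trimethylsilyl enol ether F2. MeLi in THF at 0 °C cleaves the Si–O bond of F2 to regenerate enolate 33, which is triflated with Comins' reagent, and the route is rejoined at 34.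

Step 18 (selective oxidative cleavage). OsO4 may also attack the enoate, or the cleavage may over-oxidise. The fallback sets out from 22, where the terminal alkene is the only alkene. OsO4/NaIO4 gives the aldehyde imide F3, and CH(OMe)3 with pyridinium p-toluenesulfonate in MeOH masks it as the dimethyl acetal imide F4. LiBH4 then removes the auxiliary to give the acetal alcohol F5, Dess–Martin oxidation gives the acetal aldehyde F6, and the LiCl/DBU olefination with 12 gives the acetal enoate F7. Pyridinium p-toluenesulfonate in wet acetone releases the aldehyde, and the route is rejoined at 27.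

Step 15 (borohydride removal of the auxiliary from a hindered α-ethyl β-silyloxy imide). Reduction can be slow or open the oxazolidinone ring instead. The fallback sets out from 21, before silylation. AlMe3 with MeNHOMe·HCl transamidates the free β-hydroxy imide to the Weinreb amide F8, TBSOTf with 2,6-lutidine gives the silylated Weinreb amide F9, and i-Bu2AlH at −78 °C reduces F9 directly to the aldehyde, so the route is rejoined at 24 without passing through 22 and 23.

## Further compounds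

F1 | step 21 | 2-(trimethylsilyl)ethyl (2E,4S,5S,6S,7Z,9E,11E,13E)-5-(tert-butyldimethylsilyloxy)-2,4,12-triethyl-6,10-dimethyl-14-phenyl-8-(trimethylsilyloxy)tetradeca-2,7,9,11,13-pentaenoate | C[Si](C)(C)OC(=C\[C@H](C)[C@H](O[Si](C)(C)C(C)(C)C)[C@@H](CC)/C=C(\CC)C(=O)OCC[Si](C)(C)C)/C=C(C)/C=C(CC)/C=C/c1ccccc1
F2 | step 21 | 2-(trimethylsilyl)ethyl (1S,2S,3S,3aS,4R,5S,7aR)-2-(tert-butyldimethylsilyloxy)-3,4-diethyl-5-[(1E,3E)-2-ethyl-4-phenylbuta-1,3-dien-1-yl]-1,5-dimethyl-7-(trimethylsilyloxy)-2,3,3a,4,5,7a-hexahydro-1H-indene-4-carboxylate | CCC(/C=C/c1ccccc1)=C\[C@@]1(C)C=C(O[Si](C)(C)C)[C@@H]2[C@H]([C@H](CC)[C@@H](O[Si](C)(C)C(C)(C)C)[C@H]2C)[C@@]1(CC)C(=O)OCC[Si](C)(C)C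
F3 | step 18 | (R)-4-benzyl-3-[(2R,3S,4S)-3-(tert-butyldimethylsilyloxy)-2-ethyl-4-methyl-6-oxohexanoyl]oxazolidin-2-one | O=CC[C@H](C)[C@H](O[Si](C)(C)C(C)(C)C)[C@@H](CC)C(=O)N1[C@H](Cc2ccccc2)COC1=O
F4 | step 18 | (R)-4-benzyl-3-[(2R,3S,4S)-3-(tert-butyldimethylsilyloxy)-2-ethyl-6,6-dimethoxy-4-methylhexanoyl]oxazolidin-2-one | COC(OC)C[C@H](C)[C@H](O[Si](C)(C)C(C)(C)C)[C@@H](CC)C(=O)N1[C@H](Cc2ccccc2)COC1=O
F5 | step 18 | (2S,3S,4S)-3-(tert-butyldimethylsilyloxy)-2-ethyl-6,6-dimethoxy-4-methylhexan-1-ol | COC(OC)C[C@H](C)[C@H](O[Si](C)(C)C(C)(C)C)[C@@H](CC)CO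
F6 | step 18 | (2R,3S,4S)-3-(tert-butyldimethylsilyloxy)-2-ethyl-6,6-dimethoxy-4-methylhexanal | COC(OC)C[C@H](C)[C@H](O[Si](C)(C)C(C)(C)C)[C@@H](CC)C=O
F7 | step 18 | 2-(trimethylsilyl)ethyl (2E,4S,5S,6S)-5-(tert-butyldimethylsilyloxy)-2,4-diethyl-8,8-dimethoxy-6-methyloct-2-enoate | COC(OC)C[C@H](C)[C@H](O[Si](C)(C)C(C)(C)C)[C@@H](CC)/C=C(\CC)C(=O)OCC[Si](C)(C)C
F8 | step 15 | (2R,3S,4S)-2-ethyl-3-hydroxy-N-methoxy-N,4-dimethylhept-6-enamide | C=CC[C@H](C)[C@H](O)[C@@H](CC)C(=O)N(C)OC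
F9 | step 15 | (2R,3S,4S)-3-(tert-butyldimethylsilyloxy)-2-ethyl-N-methoxy-N,4-dimethylhept-6-enamide | C=CC[C@H](C)[C@H](O[Si](C)(C)C(C)(C)C)[C@@H](CC)C(=O)N(C)OC
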